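**Plan**

- Unit 1 is the flavan-3,4-diol half (plain locants); unit 2 is the 4-arylflavan-3-ol half (primed locants).
- Cuts: O1'–C2' (etherification) and C2'–aryl (Grignard addition); O1'–C8a', by deleting O1' from ring C of unit 2, which leaves a 3-aryl-indan-1-one; the C(=O)–C8a' bond of that indanone (aryllithium acylation) and C4'–C6 (conjugate arylation); in unit 1, O1–C2 and the chalcone C=C.
- Enabling feature: in the indanone the carbonyl-bearing aryl carbon C8a' lies ortho to the C8' oxygen of ring A of unit 2. No electrophilic closure onto ring A reaches this carbon, but as an ortho-alkoxylated aryl carbon it migrates readily from carbon to oxygen.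
- Forward order: ring C of unit 1 (chalcone epoxide to dihydroflavonol), the C6–C4' bond, the five-membered carbocycle, its expansion by one oxygen atom to the lactone ring C of unit 2, α-oxygenation, opening with the aryl Grignard reagent, and reclosure at O1'–C2'.
- Stereochemistry: C2/C3 from a poly-L-leucine epoxidation; C4 from hydride addition cis to O3; C4' from (R)-BINAP–rhodium conjugate arylation; C3' from C4' (trans hydroxylation); C2' from chelation-controlled Grignard addition followed by Mitsunobu inversion.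

Key step: step 16

Abbreviations: Bn = benzyl, TBS = tert-butyldimethylsilyl, MOM = methoxymethyl. Ar1 = (2R,3R,4R)-3,7,8-tris(benzyloxy)-2-[4-(benzyloxy)phenyl]-4-[(tert-butyldimethylsilyl)oxy]chroman-6-yl, i.e. protected unit 1 bonded through C6.

Assumption: the sense of induction in steps 5 and 14 is taken from the established behaviour of poly-L-leucine towards chalcones and of (R)-BINAP–rhodium towards (E)-enoates.

**Route**

Step 1
Reactants: 1 gallacetophenone (2,3,4-trihydroxyacetophenone)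
Product: 2 1-[3,4-bis(benzyloxy)-2-hydroxyphenyl]ethan-1-one
Conditions: BnBr (2 equiv), K2CO3, DMF, rt
Reagents that add atoms: benzyl bromide, BrCc1ccccc1
Why: Williamson etherification; the 2-hydroxyl is hydrogen-bonded to the acetyl group, is the least nucleophilic of the three phenols and should stay free with two equivalents of halide.

Step 2
Reactants: 2 1-[3,4-bis(benzyloxy)-2-hydroxyphenyl]ethan-1-one
Product: 3 1-[3,4-bis(benzyloxy)-5-bromo-2-hydroxyphenyl]ethan-1-one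
Conditions: N-bromosuccinimide, MeCN, 0 °C
Reagents that add atoms: N-bromosuccinimide, O=C1CCC(=O)N1Br
Why: Electrophilic aromatic bromination; C5 (the later C6 of unit 1) is para to the free phenol and ortho to a benzyloxy group, whereas the only other open position is ortho to the acetyl group.

Step 3
Reactants: 3 1-[3,4-bis(benzyloxy)-5-bromo-2-hydroxyphenyl]ethan-1-one
Product: 4 1-[3,4-bis(benzyloxy)-5-bromo-2-(methoxymethoxy)phenyl]ethan-1-one
Conditions: NaH, MOMCl, DMF, 0 °C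
Reagents that add atoms: chloromethyl methyl ether, COCCl
Why: O-alkylation of the sodium phenoxide; the acetal blocks the phenol during condensation and epoxidation and is lost under the acid of step 6.

Step 4
Reactants: 4 1-[3,4-bis(benzyloxy)-5-bromo-2-(methoxymethoxy)phenyl]ethan-1-one; 5 4-(benzyloxy)benzaldehyde
Product: 6 (E)-1-[3,4-bis(benzyloxy)-5-bromo-2-(methoxymethoxy)phenyl]-3-[4-(benzyloxy)phenyl]prop-2-en-1-one
Conditions: KOH, EtOH/THF, rt
Reagents that add atoms: none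
Why: Claisen–Schmidt condensation of a methyl ketone with a non-enolisable aldehyde; dehydration of the aldol should give the (E)-chalcone.

Step 5
Reactants: 6 (E)-chalcone
Product: 7 [3,4-bis(benzyloxy)-5-bromo-2-(methoxymethoxy)phenyl]{(2R,3S)-3-[4-(benzyloxy)phenyl]oxiran-2-yl}methanone
Conditions: poly-L-leucine, urea–H2O2, DBU, THF, rt
Reagents that add atoms: urea–hydrogen peroxide, NC(N)=O.OO
Why: Juliá–Colonna epoxidation; hydroperoxide bound to the helical poly-L-leucine adds to the enone face that gives the (2R,3S)-trans-epoxide, which fixes the later C3 directly and C2 after inversion.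

Step 6
Reactants: 7 (2R,3S)-epoxy ketone
Product: 9 (2R,3R)-7,8-bis(benzyloxy)-2-[4-(benzyloxy)phenyl]-6-bromo-3-hydroxychroman-4-one, via free phenol epoxide 8 (not isolated)
Conditions: HCl (conc. aq), MeOH/THF, 50 °C
Reagents that add atoms: none
Why: Acid removes the MOM acetal and the freed phenol opens the activated epoxide at the 4-alkoxybenzylic carbon (6-endo, inversion, or capture of the benzylic cation trans to the hydroxyl), the standard chalcone-epoxide route to 2,3-trans-dihydroflavonols, with the oxygen-bearing C3 untouched.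

Step 7
Reactants: 9 (2R,3R)-dihydroflavonol
Product: 10 (2R,3R)-3,7,8-tris(benzyloxy)-2-[4-(benzyloxy)phenyl]-6-bromochroman-4-one
Conditions: benzyl 2,2,2-trichloroacetimidate, TfOH (cat.), CH2Cl2/cyclohexane, 0 °C
Reagents that add atoms: benzyl 2,2,2-trichloroacetimidate, N=C(OCc1ccccc1)C(Cl)(Cl)Cl
Why: Acid-catalysed imidate benzylation, established for α-hydroxy carbonyl compounds, avoids the base that would open, epimerise or dehydrogenate a dihydroflavonol.

Step 8
Reactants: 10 3-O-benzyl dihydroflavonol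
Product: 11 (2R,3S,4R)-3,7,8-tris(benzyloxy)-2-[4-(benzyloxy)phenyl]-6-bromochroman-4-ol (2,3-trans-3,4-trans)
Conditions: NaBH4, MeOH/THF, 0 °C
Reagents that add atoms: none
Why: Borohydride reduction; axial hydride delivery to the half-chair chromanone with equatorial 2-aryl and 3-benzyloxy groups should give the equatorial 4-hydroxyl, the 3,4-trans outcome known for 2,3-trans-dihydroflavonols.

Step 9
Reactants: 11 (2R,3S,4R)-chroman-4-ol
Product: 12 Ar1–Br, (2R,3R,4R)-3,7,8-tris(benzyloxy)-2-[4-(benzyloxy)phenyl]-6-bromo-4-[(tert-butyldimethylsilyl)oxy]chroman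
Conditions: TBSCl, imidazole, DMAP (cat.), DMF, rt
Reagents that add atoms: tert-butyldimethylsilyl chloride, CC(C)(C)[Si](C)(C)Cl
Why: Silylation of the only hydroxyl; a silyl ether on the ionisable benzylic C4 oxygen survives organolithium, peracid, hydride and hydrogenolysis conditions and is removed last with fluoride.

Step 10
Reactants: 12 Ar1–Br
Product: 14 Ar1–B(OH)2 (the C6 boronic acid of protected unit 1), via aryllithium 13 (not isolated)
Conditions: B(Oi-Pr)3, n-BuLi, THF/toluene, −78 °C; then AcOH, H2O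
Reagents that add atoms: triisopropyl borate, CC(C)OB(OC(C)C)OC(C)C; water, O
Why: Bromine–lithium exchange with in situ borate trapping and hydrolysis, the standard boronic acid synthesis; the in situ quench keeps the ortho-benzyloxy aryllithium from rearranging.

Step 11
Reactants: 15 2-bromo-3-hydroxy-4-methoxybenzaldehyde
Product: 16 2-bromo-3,4-dihydroxybenzaldehyde
Conditions: BBr3, CH2Cl2, −78 → 0 °C; H2O
Reagents that add atoms: none
Why: Lewis-acid cleavage of an aryl methyl ether, which the aldehyde and the aryl bromide tolerate.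

Step 12
Reactants: 16 2-bromo-3,4-dihydroxybenzaldehyde
Product: 17 3,4-bis(benzyloxy)-2-bromobenzaldehyde
Conditions: BnBr, K2CO3, DMF, 50 °C
Reagents that add atoms: benzyl bromide, BrCc1ccccc1
Why: Williamson etherification of both phenols, giving the same hydrogenolysable protection as in unit 1.

Step 13
Reactants: 17 3,4-bis(benzyloxy)-2-bromobenzaldehyde
Product: 18 (E)-3-[3,4-bis(benzyloxy)-2-bromophenyl]-N-methoxy-N-methylprop-2-enamide
Conditions: (EtO)2P(O)CH2C(O)N(OMe)Me, NaH, THF, 0 °C → rt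
Reagents that add atoms: diethyl [2-(methoxy(methyl)amino)-2-oxoethyl]phosphonate, CCOP(=O)(OCC)CC(=O)N(C)OC
Why: Horner–Wadsworth–Emmons olefination with a stabilised phosphonate anion, which should give the (E)-enamide.

Step 14
Reactants: 14 Ar1–B(OH)2; 18 (E)-cinnamic Weinreb amide
Product: 19 (3S)-3-Ar1-3-[3,4-bis(benzyloxy)-2-bromophenyl]-N-methoxy-N-methylpropanamide
Conditions: Rh(acac)(C2H4)2 (cat.), (R)-BINAP, K2CO3, 1,4-dioxane/H2O, 90 °C
Reagents that add atoms: none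
Why: Hayashi–Miyaura conjugate arylation (transmetallation to an aryl–rhodium species, enamide insertion, hydrolysis of the rhodium enolate), known for α,β-unsaturated amides and tolerant of aryl bromides; (R)-BINAP, the ligand that turns (E)-crotonates into (S)-3-arylbutanoates, should place Ar1 on the face that gives the required C4' centre under catalyst control.

Step 15
Reactants: 19 (3S)-bromo Weinreb amide
Product: 21 (3R)-3-Ar1-6,7-bis(benzyloxy)-2,3-dihydro-1H-inden-1-one, via aryllithium 20 (not isolated)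
Conditions: t-BuLi (2 equiv), THF, −78 °C; then AcOH
Reagents that add atoms: none
Why: Parham cyclisation; bromine–lithium exchange outruns deprotonation at −78 °C and the aryllithium acylates on the Weinreb amide (5-exo-trig), whose chelated tetrahedral adduct prevents over-addition, so the bromine atom alone places the carbonyl next to the C8' oxygen.

Step 16
Reactants: 21 (3R)-3-Ar1-6,7-bis(benzyloxy)indan-1-one
Product: 23 (4R)-4-Ar1-7,8-bis(benzyloxy)chroman-2-one (3,4-dihydrocoumarin), via Criegee adduct 22 (not isolated)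
Conditions: mCPBA, Na2HPO4, CH2Cl2, 0 °C → rt
Reagents that add atoms: 3-chloroperbenzoic acid, OOC(=O)c1cccc(Cl)c1
Why: Baeyer–Villiger oxidation: the peracid adds to the indanone carbonyl and the Criegee adduct 22 rearranges by a 1,2-shift of the aryl carbon C8a' from carbon to oxygen with loss of 3-chlorobenzoate, which creates the O1'–C8a' bond. The closest known reaction is the peracid oxidation of 7-alkoxyindan-1-ones to 8-alkoxy-3,4-dihydrocoumarins. The six-membered lactone ring C of unit 2 arises by expansion of the five-membered carbocycle (oxygen inserted between C2' and C8a'), not by a cyclisation, so the only geometric demand is the antiperiplanar alignment of the migrating bond with the O–O bond. No stereocentre is formed, and C4', β to the carbonyl, is a spectator. The selectivity needed is aryl over methylene migration, and it is secured by the C8' benzyloxy group ortho to C8a', which stabilises the positive charge developing on the migrating carbon. The phosphate buffer removes the acid that would promote arene hydroxylation or ionise the C4 silyl ether, which should keep the electron-rich rings intact.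

Step 17
Reactants: 23 (4R)-dihydrocoumarin
Product: 25 (3R,4R)-4-Ar1-7,8-bis(benzyloxy)-3-hydroxychroman-2-one (3,4-trans), via potassium enolate 24 (not isolated)
Conditions: KN(SiMe3)2, THF, −78 °C; 2-(phenylsulfonyl)-3-phenyloxaziridine; then AcOH
Reagents that add atoms: 2-(phenylsulfonyl)-3-phenyloxaziridine, O=S(=O)(c1ccccc1)N1OC1c1ccccc1
Why: Enolate hydroxylation with a Davis oxaziridine; the oxidant should approach the lactone enolate anti to the pseudoaxial C4' aryl group and set C3' trans to C4' under substrate control.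

Step 18
Reactants: 25 (3R,4R)-3-hydroxy lactone
Product: 26 (3R,4R)-4-Ar1-3,7,8-tris(benzyloxy)chroman-2-one
Conditions: BnBr, Ag2O, 4 Å sieves, CH2Cl2, rt, dark
Reagents that add atoms: benzyl bromide, BrCc1ccccc1
Why: Ag2O-mediated benzylation, the neutral method used for α-hydroxy esters, avoids both base (epimerisation at C3', lactone opening) and acid (ionisation of the C4 silyl ether).

Step 19
Reactants: 26 (3R,4R)-3-benzyloxy lactone
Product: 27 (3R,4R)-4-Ar1-3,7,8-tris(benzyloxy)chroman-2-ol (lactol, both C2' epimers)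
Conditions: i-Bu2AlH, CH2Cl2, −78 °C; aq KNa tartrate
Reagents that add atoms: none
Why: Partial reduction of a lactone to the lactol; the tetrahedral aluminium alkoxide persists at −78 °C until work-up, so over-reduction should not occur.

Step 20
Reactants: 27 lactol; 28 1-(benzyloxy)-4-bromobenzene
Product: 30 (1R,2R,3R)-3-Ar1-2-(benzyloxy)-1-[4-(benzyloxy)phenyl]-3-[3,4-bis(benzyloxy)-2-hydroxyphenyl]propan-1-ol, via arylmagnesium bromide 29 (not isolated)
Conditions: 28, Mg, THF, 40 °C; then 27, THF/CH2Cl2, −78 → −20 °C; then H2O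
Reagents that add atoms: none
Why: Grignard addition to the ring-opened aldehyde form of the lactol under Cram chelation control; magnesium bridging the aldehyde oxygen and the C3' benzyloxy group exposes the face remote from the C4' diarylmethyl group and should give the 2',3'-syn alcohol.

Step 21
Reactants: 30 (1R,2R,3R)-phenol alcohol
Product: 31 (2S,3R,4R)-4-Ar1-3,7,8-tris(benzyloxy)-2-[4-(benzyloxy)phenyl]chroman (2,3-trans-3,4-trans)
Conditions: PPh3, DIAD, THF, 0 °C → rt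
Reagents that add atoms: none
Why: Intramolecular Mitsunobu etherification (6-exo-tet); the phenol displaces the activated benzylic oxygen with inversion at C2', re-forming O1'–C2' and giving the all-equatorial flavan, which is also the thermodynamically preferred isomer.

Step 22
Reactants: 31 octabenzyl silyl ether
Product: 32 (2S,3R,4S)-4-[(2R,3R,4R)-4-[(tert-butyldimethylsilyl)oxy]-3,7,8-trihydroxy-2-(4-hydroxyphenyl)chroman-6-yl]-2-(4-hydroxyphenyl)chroman-3,7,8-triol
Conditions: H2 (1 atm), Pd(OH)2/C, THF/MeOH, rt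
Reagents that add atoms: none
Why: Hydrogenolysis of the eight benzyl ethers under neutral conditions; the cyclic benzylic ethers and the silyl-protected C4 oxygen are expected to resist, which is why C4 stays silylated at this stage.

Step 23
Reactants: 32 4-O-silyl polyphenol
Product: 33 (2R,3S,4R)-6-[(2S,3R,4S)-3,7,8-trihydroxy-2-(4-hydroxyphenyl)chroman-4-yl]-2-(4-hydroxyphenyl)chroman-3,4,7,8-tetrol (CNP0391561.6)
Conditions: HF·pyridine, pyridine, THF, 0 °C → rt
Reagents that add atoms: none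
Why: Fluoride-mediated desilylation buffered with pyridine, mild enough not to ionise the free flavan-4-ol and free of the strong base that would oxidise the catechol-type rings.

**Compound list**

1 | gallacetophenone, 1-(2,3,4-trihydroxyphenyl)ethan-1-one | CC(=O)c1ccc(O)c(O)c1O | starting material
2 | 1-[3,4-bis(benzyloxy)-2-hydroxyphenyl]ethan-1-one | CC(=O)c1ccc(OCc2ccccc2)c(OCc2ccccc2)c1O | intermediate
3 | 1-[3,4-bis(benzyloxy)-5-bromo-2-hydroxyphenyl]ethan-1-one | CC(=O)c1cc(Br)c(OCc2ccccc2)c(OCc2ccccc2)c1O | intermediate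
4 | 1-[3,4-bis(benzyloxy)-5-bromo-2-(methoxymethoxy)phenyl]ethan-1-one | CC(=O)c1cc(Br)c(OCc2ccccc2)c(OCc2ccccc2)c1OCOC | intermediate
5 | 4-(benzyloxy)benzaldehyde | O=Cc1ccc(OCc2ccccc2)cc1 | starting material
6 | (E)-1-[3,4-bis(benzyloxy)-5-bromo-2-(methoxymethoxy)phenyl]-3-[4-(benzyloxy)phenyl]prop-2-en-1-one | O=C(/C=C/c1ccc(OCc2ccccc2)cc1)c1cc(Br)c(OCc2ccccc2)c(OCc2ccccc2)c1OCOC | intermediate
7 | [3,4-bis(benzyloxy)-5-bromo-2-(methoxymethoxy)phenyl]{(2R,3S)-3-[4-(benzyloxy)phenyl]oxiran-2-yl}methanone | O=C([C@@H]1O[C@H]1c1ccc(OCc2ccccc2)cc1)c1cc(Br)c(OCc2ccccc2)c(OCc2ccccc2)c1OCOC | intermediate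
8 | [3,4-bis(benzyloxy)-5-bromo-2-hydroxyphenyl]{(2R,3S)-3-[4-(benzyloxy)phenyl]oxiran-2-yl}methanone | O=C([C@@H]1O[C@H]1c1ccc(OCc2ccccc2)cc1)c1cc(Br)c(OCc2ccccc2)c(OCc2ccccc2)c1O | intermediate (not isolated)
9 | (2R,3R)-7,8-bis(benzyloxy)-2-[4-(benzyloxy)phenyl]-6-bromo-3-hydroxychroman-4-one | c9ccccc9COc1ccc([C@H]2Oc3c(cc(Br)c(OCc9ccccc9)c3OCc9ccccc9)C(=O)[C@@H]2O)cc1 | intermediate
10 | (2R,3R)-3,7,8-tris(benzyloxy)-2-[4-(benzyloxy)phenyl]-6-bromochroman-4-one | c9ccccc9COc1ccc([C@H]2Oc3c(cc(Br)c(OCc9ccccc9)c3OCc9ccccc9)C(=O)[C@@H]2OCc9ccccc9)cc1 | intermediate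
11 | (2R,3S,4R)-3,7,8-tris(benzyloxy)-2-[4-(benzyloxy)phenyl]-6-bromochroman-4-ol | c9ccccc9COc1ccc([C@H]2Oc3c(cc(Br)c(OCc9ccccc9)c3OCc9ccccc9)[C@@H](O)[C@@H]2OCc9ccccc9)cc1 | intermediate
12 | Ar1–Br, (2R,3R,4R)-3,7,8-tris(benzyloxy)-2-[4-(benzyloxy)phenyl]-6-bromo-4-[(tert-butyldimethylsilyl)oxy]chroman | c9ccccc9COc1ccc([C@H]2Oc3c(cc(Br)c(OCc9ccccc9)c3OCc9ccccc9)[C@@H](O[Si](C)(C)C(C)(C)C)[C@@H]2OCc9ccccc9)cc1 | intermediate
13 | Ar1–Li, the 6-lithio analogue of 12 | c9ccccc9COc1ccc([C@H]2Oc3c(cc([Li])c(OCc9ccccc9)c3OCc9ccccc9)[C@@H](O[Si](C)(C)C(C)(C)C)[C@@H]2OCc9ccccc9)cc1 | intermediate (not isolated)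
14 | Ar1–B(OH)2, [(2R,3R,4R)-3,7,8-tris(benzyloxy)-2-[4-(benzyloxy)phenyl]-4-[(tert-butyldimethylsilyl)oxy]chroman-6-yl]boronic acid | c9ccccc9COc1ccc([C@H]2Oc3c(cc(B(O)O)c(OCc9ccccc9)c3OCc9ccccc9)[C@@H](O[Si](C)(C)C(C)(C)C)[C@@H]2OCc9ccccc9)cc1 | intermediate
15 | 2-bromo-3-hydroxy-4-methoxybenzaldehyde | COc1ccc(C=O)c(Br)c1O | starting material
16 | 2-bromo-3,4-dihydroxybenzaldehyde | O=Cc1ccc(O)c(O)c1Br | intermediate
17 | 3,4-bis(benzyloxy)-2-bromobenzaldehyde | O=Cc1ccc(OCc2ccccc2)c(OCc2ccccc2)c1Br | intermediate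
18 | (E)-3-[3,4-bis(benzyloxy)-2-bromophenyl]-N-methoxy-N-methylprop-2-enamide | CON(C)C(=O)/C=C/c1ccc(OCc2ccccc2)c(OCc2ccccc2)c1Br | intermediate
19 | (3S)-3-Ar1-3-[3,4-bis(benzyloxy)-2-bromophenyl]-N-methoxy-N-methylpropanamide | c9ccccc9COc1ccc([C@H]2Oc3c(cc([C@H](CC(=O)N(C)OC)c5ccc(OCc9ccccc9)c(OCc9ccccc9)c5Br)c(OCc9ccccc9)c3OCc9ccccc9)[C@@H](O[Si](C)(C)C(C)(C)C)[C@@H]2OCc9ccccc9)cc1 | intermediate
20 | analogue of 19 with lithium in place of bromine, configuration unchanged | c9ccccc9COc1ccc([C@H]2Oc3c(cc([C@H](CC(=O)N(C)OC)c5ccc(OCc9ccccc9)c(OCc9ccccc9)c5[Li])c(OCc9ccccc9)c3OCc9ccccc9)[C@@H](O[Si](C)(C)C(C)(C)C)[C@@H]2OCc9ccccc9)cc1 | intermediate (not isolated)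
21 | (3R)-3-Ar1-6,7-bis(benzyloxy)-2,3-dihydro-1H-inden-1-one | c9ccccc9COc1ccc([C@H]2Oc3c(cc([C@@H]4CC(=O)c5c(OCc9ccccc9)c(OCc9ccccc9)ccc54)c(OCc9ccccc9)c3OCc9ccccc9)[C@@H](O[Si](C)(C)C(C)(C)C)[C@@H]2OCc9ccccc9)cc1 | intermediate
22 | Criegee adduct, (3R)-3-Ar1-6,7-bis(benzyloxy)-1-hydroxyindan-1-yl 3-chloroperbenzoate (C1 epimers) | c9ccccc9COc1ccc([C@H]2Oc3c(cc([C@@H]4CC(O)(OOC(=O)c6cccc(Cl)c6)c5c(OCc9ccccc9)c(OCc9ccccc9)ccc54)c(OCc9ccccc9)c3OCc9ccccc9)[C@@H](O[Si](C)(C)C(C)(C)C)[C@@H]2OCc9ccccc9)cc1 | intermediate (not isolated)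
23 | (4R)-4-Ar1-7,8-bis(benzyloxy)chroman-2-one | c9ccccc9COc1ccc([C@H]2Oc3c(cc([C@@H]4CC(=O)Oc5c(OCc9ccccc9)c(OCc9ccccc9)ccc54)c(OCc9ccccc9)c3OCc9ccccc9)[C@@H](O[Si](C)(C)C(C)(C)C)[C@@H]2OCc9ccccc9)cc1 | intermediate
24 | potassium (4R)-4-Ar1-7,8-bis(benzyloxy)-4H-chromen-2-olate | c9ccccc9COc1ccc([C@H]2Oc3c(cc([C@@H]4C=C([O-])Oc5c(OCc9ccccc9)c(OCc9ccccc9)ccc54)c(OCc9ccccc9)c3OCc9ccccc9)[C@@H](O[Si](C)(C)C(C)(C)C)[C@@H]2OCc9ccccc9)cc1.[K+] | intermediate (not isolated)
25 | (3R,4R)-4-Ar1-7,8-bis(benzyloxy)-3-hydroxychroman-2-one | c9ccccc9COc1ccc([C@H]2Oc3c(cc([C@@H]4[C@@H](O)C(=O)Oc5c(OCc9ccccc9)c(OCc9ccccc9)ccc54)c(OCc9ccccc9)c3OCc9ccccc9)[C@@H](O[Si](C)(C)C(C)(C)C)[C@@H]2OCc9ccccc9)cc1 | intermediate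
26 | (3R,4R)-4-Ar1-3,7,8-tris(benzyloxy)chroman-2-one | c9ccccc9COc1ccc([C@H]2Oc3c(cc([C@@H]4[C@@H](OCc9ccccc9)C(=O)Oc5c(OCc9ccccc9)c(OCc9ccccc9)ccc54)c(OCc9ccccc9)c3OCc9ccccc9)[C@@H](O[Si](C)(C)C(C)(C)C)[C@@H]2OCc9ccccc9)cc1 | intermediate
27 | (3R,4R)-4-Ar1-3,7,8-tris(benzyloxy)chroman-2-ol (both C2 epimers) | c9ccccc9COc1ccc([C@H]2Oc3c(cc([C@@H]4[C@@H](OCc9ccccc9)C(O)Oc5c(OCc9ccccc9)c(OCc9ccccc9)ccc54)c(OCc9ccccc9)c3OCc9ccccc9)[C@@H](O[Si](C)(C)C(C)(C)C)[C@@H]2OCc9ccccc9)cc1 | intermediate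
28 | 1-(benzyloxy)-4-bromobenzene | Brc1ccc(OCc2ccccc2)cc1 | starting material
29 | [4-(benzyloxy)phenyl]magnesium bromide | Br[Mg]c1ccc(OCc2ccccc2)cc1 | intermediate (not isolated)
30 | (1R,2R,3R)-3-Ar1-2-(benzyloxy)-1-[4-(benzyloxy)phenyl]-3-[3,4-bis(benzyloxy)-2-hydroxyphenyl]propan-1-ol | c9ccccc9COc1ccc([C@H]2Oc3c(cc([C@@H](c5ccc(OCc9ccccc9)c(OCc9ccccc9)c5O)[C@@H](OCc9ccccc9)[C@H](O)c6ccc(OCc9ccccc9)cc6)c(OCc9ccccc9)c3OCc9ccccc9)[C@@H](O[Si](C)(C)C(C)(C)C)[C@@H]2OCc9ccccc9)cc1 | intermediate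
31 | (2S,3R,4R)-4-Ar1-3,7,8-tris(benzyloxy)-2-[4-(benzyloxy)phenyl]chroman | c9ccccc9COc1ccc([C@H]2Oc3c(cc([C@H]4c5ccc(OCc9ccccc9)c(OCc9ccccc9)c5O[C@@H](c5ccc(OCc9ccccc9)cc5)[C@@H]4OCc9ccccc9)c(OCc9ccccc9)c3OCc9ccccc9)[C@@H](O[Si](C)(C)C(C)(C)C)[C@@H]2OCc9ccccc9)cc1 | intermediate
32 | (2S,3R,4S)-4-[(2R,3R,4R)-4-[(tert-butyldimethylsilyl)oxy]-3,7,8-trihydroxy-2-(4-hydroxyphenyl)chroman-6-yl]-2-(4-hydroxyphenyl)chroman-3,7,8-triol | Oc1ccc([C@H]2Oc3c(cc([C@H]4c5ccc(O)c(O)c5O[C@@H](c5ccc(O)cc5)[C@@H]4O)c(O)c3O)[C@@H](O[Si](C)(C)C(C)(C)C)[C@@H]2O)cc1 | intermediate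
33 | (2R,3S,4R)-6-[(2S,3R,4S)-3,7,8-trihydroxy-2-(4-hydroxyphenyl)chroman-4-yl]-2-(4-hydroxyphenyl)chroman-3,4,7,8-tetrol (CNP0391561.6) | Oc1ccc([C@H]2Oc3c(cc([C@H]4c5ccc(O)c(O)c5O[C@@H](c5ccc(O)cc5)[C@@H]4O)c(O)c3O)[C@@H](O)[C@@H]2O)cc1 | target

**Step count**

Total: 23 steps. Longest linear sequence: 20 steps (steps 1–10, then 14–23); steps 11–13 form the side branch.

**Steps most likely to fail**

1. Step 14. Insertion of the hindered ortho-bromo cinnamamide into the aryl–rhodium bond may be slow enough for protodeboronation of 14 to take over, and discrimination between the two aryl-flanked faces may fall short. The fallback sets out from 12 and 17 and returns at 19, with auxiliary control in place of catalyst control.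
   - 17 is condensed under Masamune–Roush Horner–Wadsworth–Emmons conditions (LiCl, i-Pr2NEt, MeCN) with diethyl {2-oxo-2-[(4R)-2-oxo-4-phenyl-1,3-oxazolidin-3-yl]ethyl}phosphonate to give the N-enoyl oxazolidinone, (4R)-3-{(2E)-3-[3,4-bis(benzyloxy)-2-bromophenyl]prop-2-enoyl}-4-phenyl-1,3-oxazolidin-2-one F1.
   - 12 is lithiated as in step 10 to the aryllithium 13 and transmetallated with MgBr2·OEt2 to the arylmagnesium bromide Ar1–MgBr F2.
   - In the presence of CuBr·SMe2 (THF, −40 °C), F2 should add to the magnesium-chelated s-cis imide from the face opposite the phenyl group to give the adduct (4R)-3-{(3S)-3-Ar1-3-[3,4-bis(benzyloxy)-2-bromophenyl]propanoyl}-4-phenyl-1,3-oxazolidin-2-one F3.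
   - Treatment of F3 with Me2AlN(OMe)Me (from AlMe3 and MeNH(OMe)·HCl, CH2Cl2, 0 °C) exchanges the auxiliary for the Weinreb amide and delivers 19.

2. Step 16. Addition of the peracid to the electron-rich, conjugated ketone may be slow, so that oxidation of the benzyloxylated rings or of benzylic positions intervenes before the Criegee adduct rearranges. The fallback sets out from 19 and returns at 23; it makes the O1'–C8a' bond by a boron-to-oxygen aryl shift instead.
   - Miyaura borylation of 19 (B2pin2, Pd(dppf)Cl2, KOAc, 1,4-dioxane, 90 °C) should give the aryl pinacol boronate, 19 with 4,4,5,5-tetramethyl-1,3,2-dioxaborolan-2-yl in place of bromine, F4.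
   - Oxidation with NaBO3·4H2O (THF/H2O, rt) should give the phenol, 19 with hydroxyl in place of bromine, F5.
   - Warming F5 with a catalytic amount of pyridinium p-toluenesulfonate in toluene (60 °C) should close the lactone 23 with loss of N,O-dimethylhydroxylamine.

3. Step 20. Open-chain (Felkin–Anh) addition may compete with the chelated pathway and erode the selectivity at C2', and the α-benzyloxy aldehyde may epimerise at C3' before it is trapped. The fallback sets out from 26 and returns at 30; it sets C2' by reagent-controlled reduction instead of addition.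
   - Aminolysis of 26 with MeNH(OMe)·HCl and i-PrMgCl (THF, −20 °C) should give the phenolic Weinreb amide (2R,3R)-3-Ar1-2-(benzyloxy)-3-[3,4-bis(benzyloxy)-2-hydroxyphenyl]-N-methoxy-N-methylpropanamide F6.
   - Excess 29 should convert F6 without over-addition into the aryl ketone (2R,3R)-3-Ar1-2-(benzyloxy)-1-[4-(benzyloxy)phenyl]-3-[3,4-bis(benzyloxy)-2-hydroxyphenyl]propan-1-one F7.
   - Corey–Bakshi–Shibata reduction of F7 with the (R)-configured 2-methyl oxazaborolidine and BH3·SMe2 should give 30; the aryl group is expected to act as the large substituent, a sense that coincides with the Felkin–Anh preference of the α-benzyloxy ketone.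

Further compounds
F1 | step 14 | (4R)-3-{(2E)-3-[3,4-bis(benzyloxy)-2-bromophenyl]prop-2-enoyl}-4-phenyl-1,3-oxazolidin-2-one | O=C(/C=C/c1ccc(OCc2ccccc2)c(OCc2ccccc2)c1Br)N1[C@H](c2ccccc2)COC1=O
F2 | step 14 | Ar1–MgBr, the 6-bromomagnesio analogue of 12 | c9ccccc9COc1ccc([C@H]2Oc3c(cc([Mg]Br)c(OCc9ccccc9)c3OCc9ccccc9)[C@@H](O[Si](C)(C)C(C)(C)C)[C@@H]2OCc9ccccc9)cc1
F3 | step 14 | (4R)-3-{(3S)-3-Ar1-3-[3,4-bis(benzyloxy)-2-bromophenyl]propanoyl}-4-phenyl-1,3-oxazolidin-2-one | c9ccccc9COc1ccc([C@H]2Oc3c(cc([C@H](CC(=O)N4[C@H](c9ccccc9)COC4=O)c5ccc(OCc9ccccc9)c(OCc9ccccc9)c5Br)c(OCc9ccccc9)c3OCc9ccccc9)[C@@H](O[Si](C)(C)C(C)(C)C)[C@@H]2OCc9ccccc9)cc1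
F4 | step 16 | aryl pinacol boronate, 19 with 4,4,5,5-tetramethyl-1,3,2-dioxaborolan-2-yl in place of bromine | c9ccccc9COc1ccc([C@H]2Oc3c(cc([C@H](CC(=O)N(C)OC)c5ccc(OCc9ccccc9)c(OCc9ccccc9)c5B6OC(C)(C)C(C)(C)O6)c(OCc9ccccc9)c3OCc9ccccc9)[C@@H](O[Si](C)(C)C(C)(C)C)[C@@H]2OCc9ccccc9)cc1
F5 | step 16 | phenol, 19 with hydroxyl in place of bromine | c9ccccc9COc1ccc([C@H]2Oc3c(cc([C@H](CC(=O)N(C)OC)c5ccc(OCc9ccccc9)c(OCc9ccccc9)c5O)c(OCc9ccccc9)c3OCc9ccccc9)[C@@H](O[Si](C)(C)C(C)(C)C)[C@@H]2OCc9ccccc9)cc1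
F6 | step 20 | (2R,3R)-3-Ar1-2-(benzyloxy)-3-[3,4-bis(benzyloxy)-2-hydroxyphenyl]-N-methoxy-N-methylpropanamide | c9ccccc9COc1ccc([C@H]2Oc3c(cc([C@@H](c5ccc(OCc9ccccc9)c(OCc9ccccc9)c5O)[C@@H](OCc9ccccc9)C(=O)N(C)OC)c(OCc9ccccc9)c3OCc9ccccc9)[C@@H](O[Si](C)(C)C(C)(C)C)[C@@H]2OCc9ccccc9)cc1
F7 | step 20 | (2R,3R)-3-Ar1-2-(benzyloxy)-1-[4-(benzyloxy)phenyl]-3-[3,4-bis(benzyloxy)-2-hydroxyphenyl]propan-1-one | c9ccccc9COc1ccc([C@H]2Oc3c(cc([C@@H](c5ccc(OCc9ccccc9)c(OCc9ccccc9)c5O)[C@@H](OCc9ccccc9)C(=O)c6ccc(OCc9ccccc9)cc6)c(OCc9ccccc9)c3OCc9ccccc9)[C@@H](O[Si](C)(C)C(C)(C)C)[C@@H]2OCc9ccccc9)cc1
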